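| flask | solid substrate | partner | protic impurity | remark | time |
|---|---|---|---|---|---|
| dusk | 0.10 M | 1.1 equiv (fed, over 2.0 min) | 0.030 M | run made earlier; the fed solution adds 1.0 times the starting volume |  |
| dawn | 0.10 M | 2.8 equiv (fed, over 2.0 min) | 0.030 M | run made earlier; the fed solution adds 1.0 times the starting volume |  |
| south | 0.10 M | 1.30 equiv (fed, over 2.0 min) | 0.0300 M | the fed solution adds 1.0 times the starting volume | 2.0 min |
| south-east | 0.10 M | 5.20 equiv | 0.0300 M | everything together at the start, the whole solution of partner included, so that from the start the volume is larger by 1.0 times the starting volume | 2.0 min |

- dusk (time / s: target / %, solid substrate / %): 10.0: 0, 60; 12.0: 2, 56; 25.0: 0, 38; 40.0: 5, 25; 80.0: 14, 0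
- dawn (time / s: target / %, solid substrate / %): 15.0: 0, 50; 30.0: 5, 34; 50.0: 12, 12; 60.0: 23, 2; 80.0: 36, 0

(each reading ± 1.5 percentage points)

- amounts are per litre of the starting volume; all of the dose is in the solution fed
- the analysis behind the earlier runs scatters by 1.5 percentage points, standard deviation
- at the start none of the solid substrate is in solution
- what has only dissolved of solid substrate counts as not reacted
- a reading or a percentage of target counts all its forms, free or not

- which of the two ends with the higher amount of target, in percent of the solid substrate charged ("neither" if they lie within 2 percentage points) (south / south-east / neither)
- target at the end, in percent of the solid substrate charged, south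
- target at the end, in percent of the solid substrate charged, south-east

- Dawn read more target than dusk at 80.0 s, 36 % against 14 %, a ratio of readings of 2.57 beside a dose ratio of 2.55, so I reckoned with the fraction left, f = exp(−kE), where E, the exposure, is the time integral of the partner concentration, counted as if none were used, and the whole solid substrate counts as in solution, which makes k an apparent constant with the dissolving lag folded in.
- With a steady feed whose volume equals the starting volume, charge c per starting volume, dosing time τ and x = t/τ, I had E = cτ(x − ln(1 + x)), so dawn at 80.0 s gave 5.24 M·s and the exponent per unit of exposure, read from that single reading and carrying its scatter, k = 0.0852 /M/s, while dusk, with 2.06 M·s, gave a second value of 0.0733 /M/s.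
- For south, with 4.79 M·s, the dawn way gave 33.5 % of target and the dusk way 29.6 %, and to see which one cheated I ran dawn's k back on dusk: it gave 16.1 % against the reading of 14 %, a gap of 2.1 percentage points beside a scatter of 1.5 points, and that same scatter sits on a smaller reading in dusk, so I kept the dawn way.
- In south-east the partner is charged at 0.260 M from the start, which I treated as a pseudo-first-order case with 31.2 M·s of exposure, so I committed to 93.0 % of target there, with south-east ahead of south.
- The forecast said south-east, with 32 % for south and 85 % for south-east, calling the south-east rate “comparable to dissolution”; my numbers lie higher than its numbers in south and in south-east.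

- South ended at 31.9 % and south-east at 92.9 %, which is 7.9 points above the forecast for south-east.

    solid substrate → decomposition product (k = 7.80 × 10⁻⁶ /s)
    solid substrate ⇌ dissolved substrate, rate k2*(cs2 - [dissolved substrate]) while solid is left; crystals form when [dissolved substrate] > cs2 (solubility = 0.0560 M, k = 0.110 /s)
    dissolved substrate + target → side product (k = 0.0230 /M/s)
    solid substrate + protic impurity → quenched substrate (k = 0.0240 /M/s)
    dissolved substrate + partner → target (k = 0.120 /M/s)
    solid product ⇌ target, rate k6*(cs6 - [target]) while solid is left; crystals form when [target] > cs6 (solubility = 20.0 mM, k = 0.540 /s)

- In south at 2.00 min, dissolved substrate stood at 63.8 %, beside a fraction left of 66.5 % from my k. The neighbour of south charged with 0.520 equiv of partner has an exposure of 1.91 M·s, so k gives 15.0 % of target there, and that flask ended at 14.0 %.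

The earlier runs and the new flask stem from a simulated flask on assumed constants, and the scatter is random.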